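The route rests on cutting the tetra-ortho-oxygenated biaryl bond between C5 of ring C (the ring whose C1 carries the ether oxygen to ring B) and D1 of ring D. Both carbons are nucleophilic sites flanked by two oxygens, and the adjacent oxygens on C4 and D2 can be joined by one CH2. A single oxidative dehydrogenative coupling across this formaldehyde acetal forms the C5–D1 bond and a temporary seven-membered dioxepine ring. The precursor is the octamethylated A–B–C triaryl diether whose C4 oxygen bears a (3,5-dimethoxyphenoxy)methyl group, assembled convergently from a ring A–B bromide and a ring C–D phenol; BBr3 finally removes bridge and methyl groups.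

Key step: step 7

Remark: ring A is the terminal 2,4,6-trioxygenated phenoxy ring, ring B the central 1,3,5-trioxygenated ring, ring C the ring carrying the biaryl bond, and ring D the terminal trioxygenated phenyl ring (D1 is its biaryl carbon). Compound 11 is chiral only through its bridged biaryl axis and is handled as the racemate, which is of no consequence because the axis of 12 is not stereogenic.

Step 1
Reactants: 1 2,4,6-trimethoxyphenol; 2 3,5-dibromoanisole
Product: 3 2-(3-bromo-5-methoxyphenoxy)-1,3,5-trimethoxybenzene (ring A–B bromide)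
Conditions: 2 (3 equiv), CuI (10 mol%), picolinic acid (20 mol%), K3PO4, DMSO, 90 °C, argon
Reagents that add atoms: none
Why: Ullmann-type diaryl ether synthesis with a picolinate-ligated CuI catalyst, a system known to accept di-ortho-substituted phenoxides, while the threefold excess of the symmetrical dibromide should hold the reaction at the monoether.

Step 2
Reactants: 4 2,6-dimethoxy-1,4-benzoquinone
Product: 5 2,6-dimethoxybenzene-1,4-diol
Conditions: Na2S2O4, H2O/EtOAc, rt, argon
Reagents that add atoms: none
Why: dithionite reduction of a para-quinone to its hydroquinone, which is carried on promptly under argon because it re-oxidises in air.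

Step 3
Reactants: 6 3,5-dimethoxyphenol
Product: 7 1,3-dimethoxy-5-[(methylsulfanyl)methoxy]benzene
Conditions: NaH, DMF, 0 °C; ClCH2SMe, NaI (cat.), 0 °C to rt
Reagents that add atoms: chloromethyl methyl sulfide, CSCCl
Why: Williamson O-alkylation of the sodium phenoxide in a dipolar aprotic solvent should give the methylthiomethyl ether, a stable store for the α-chloro ether.

Step 4
Reactants: 7 1,3-dimethoxy-5-[(methylsulfanyl)methoxy]benzene
Product: 8 1-(chloromethoxy)-3,5-dimethoxybenzene (crude, used at once)
Conditions: SO2Cl2 (1.0 equiv), cyclohexene (3 equiv), CH2Cl2, −78 to 0 °C; evaporate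
Reagents that add atoms: sulfuryl chloride, O=S(=O)(Cl)Cl
Why: chlorination at sulfur followed by Pummerer-type fragmentation of the chlorosulfonium ion is the known exchange of an aryl methylthiomethyl ether into an aryl chloromethyl ether, sulfur being far more nucleophilic than the ring at −78 °C and cyclohexene trapping the methanesulfenyl chloride before it can attack the arene.

Step 5
Reactants: 8 1-(chloromethoxy)-3,5-dimethoxybenzene; 5 2,6-dimethoxybenzene-1,4-diol
Product: 9 4-[(3,5-dimethoxyphenoxy)methoxy]-2,6-dimethoxyphenol (ring C–D phenol)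
Conditions: 5 (1.5 equiv), NaH (1.5 equiv), DMF, 0 °C, argon; then 8 in THF, 0 °C to rt
Reagents that add atoms: none
Why: Williamson alkylation with a reactive α-chloro ether should go to the C4 oxygen, whose hydroxyl is the more acidic and unhindered one whereas the C1 hydroxyl is flanked and hydrogen-bonded by two methoxy groups, and the excess of hydroquinone with one equivalent of base per hydroquinone suppresses double alkylation.

Step 6
Reactants: 9 4-[(3,5-dimethoxyphenoxy)methoxy]-2,6-dimethoxyphenol; 3 2-(3-bromo-5-methoxyphenoxy)-1,3,5-trimethoxybenzene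
Product: 10 1-[(3,5-dimethoxyphenoxy)methoxy]-3,5-dimethoxy-4-[3-methoxy-5-(2,4,6-trimethoxyphenoxy)phenoxy]benzene
Conditions: 3 (1.2 equiv), CuI (10 mol%), picolinic acid (20 mol%), K3PO4, DMSO, 90 °C, argon
Reagents that add atoms: none
Why: Ullmann-type diaryl ether synthesis of the same kind as step 1, in which the formaldehyde diaryl acetal is inert to base and CuI and the C–Br bond of 3 is activated inductively by its two meta oxygens.

Step 7
Reactants: 10 1-[(3,5-dimethoxyphenoxy)methoxy]-3,5-dimethoxy-4-[3-methoxy-5-(2,4,6-trimethoxyphenoxy)phenoxy]benzene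
Product: 11 1,3,9,11-tetramethoxy-2-[3-methoxy-5-(2,4,6-trimethoxyphenoxy)phenoxy]dibenzo[d,f][1,3]dioxepine (methylene-bridged biaryl, racemic axis)
Conditions: PhI(OCOCF3)2 (1.1 equiv), BF3·OEt2 (2.2 equiv), CH2Cl2 (0.005 M), −40 °C, argon
Reagents that add atoms: none
Why: PhI(OCOCF3)2 activated by BF3·OEt2 should remove one electron from the tetra-oxygenated ring C, whose radical cation is attacked at C5 by the tethered ring D carbon ortho to the acetal oxygen (D1); a second one-electron oxidation and loss of two protons rearomatise both rings, releasing iodobenzene and trifluoroacetic acid. The closest known reaction type is the intramolecular oxidative biaryl coupling of tethered phenol ethers by trivalent iodine reagents, which also closes seven-membered rings across one-atom O–X–O bridges between two aryloxy units. The only ring closed is the seven-membered 1,3-dioxepine (C4–O–CH2–O–D2–D1–C5), formed by aryl–aryl bond formation in endo mode, since both reacting carbons and their arene bonds lie inside the new ring. No stereocentre is created, and the bridged biaryl axis of 11 arises as a racemate that loses its stereogenic character once the bridge is removed. The step needs site selectivity and chemoselectivity: the one-carbon bridge lets only the two equivalent ortho carbons of ring D reach the two equivalent positions C3 and C5 of ring C, so one constitution is possible, while ring A, although as easily oxidised, has its ortho positions blocked by methoxy groups and no nucleophile within reach, so at high dilution a hole formed there is expected to pass to ring C and be consumed by the cyclisation. Low temperature, a single equivalent of oxidant and anhydrous conditions should limit over-oxidation of the electron-rich product and quinone formation.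

Step 8
Reactants: 11 1,3,9,11-tetramethoxy-2-[3-methoxy-5-(2,4,6-trimethoxyphenoxy)phenoxy]dibenzo[d,f][1,3]dioxepine
Product: 12 3-[3-hydroxy-5-(2,4,6-trihydroxyphenoxy)phenoxy]-[1,1'-biphenyl]-2,2',4,4',6,6'-hexol (CNP0260439.0)
Conditions: BBr3 (20 equiv), CH2Cl2, −78 °C to rt, argon; then H2O, 0 °C
Reagents that add atoms: none
Why: Lewis acid-mediated ether cleavage with BBr3 should dealkylate the eight aryl methyl ethers and open the methylene acetal in the manner of a methylenedioxy group, the bridge carbon leaving as dibromomethane, while the two diaryl ether bonds offer bromide no alkyl carbon to attack and survive.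

Compound list
1 | 2,4,6-trimethoxyphenol | COc1cc(OC)c(O)c(OC)c1 | starting material
2 | 3,5-dibromoanisole | COc1cc(Br)cc(Br)c1 | starting material
3 | 2-(3-bromo-5-methoxyphenoxy)-1,3,5-trimethoxybenzene | COc1cc(Br)cc(Oc2c(OC)cc(OC)cc2OC)c1 | intermediate
4 | 2,6-dimethoxy-1,4-benzoquinone | COC1=CC(=O)C=C(OC)C1=O | starting material
5 | 2,6-dimethoxybenzene-1,4-diol | COc1cc(O)cc(OC)c1O | intermediate
6 | 3,5-dimethoxyphenol | COc1cc(O)cc(OC)c1 | starting material
7 | 1,3-dimethoxy-5-[(methylsulfanyl)methoxy]benzene | COc1cc(OCSC)cc(OC)c1 | intermediate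
8 | 1-(chloromethoxy)-3,5-dimethoxybenzene | COc1cc(OCCl)cc(OC)c1 | intermediate
9 | 4-[(3,5-dimethoxyphenoxy)methoxy]-2,6-dimethoxyphenol | COc1cc(OCOc2cc(OC)cc(OC)c2)cc(OC)c1O | intermediate
10 | 1-[(3,5-dimethoxyphenoxy)methoxy]-3,5-dimethoxy-4-[3-methoxy-5-(2,4,6-trimethoxyphenoxy)phenoxy]benzene | COc1cc(Oc2c(OC)cc(OC)cc2OC)cc(Oc2c(OC)cc(OCOc3cc(OC)cc(OC)c3)cc2OC)c1 | intermediate
11 | 1,3,9,11-tetramethoxy-2-[3-methoxy-5-(2,4,6-trimethoxyphenoxy)phenoxy]dibenzo[d,f][1,3]dioxepine | COc1cc(Oc2c(OC)cc(OC)cc2OC)cc(Oc2c(OC)cc3OCOc4cc(OC)cc(OC)c4-c3c2OC)c1 | intermediate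
12 | 3-[3-hydroxy-5-(2,4,6-trihydroxyphenoxy)phenoxy]-[1,1'-biphenyl]-2,2',4,4',6,6'-hexol | Oc1cc(Oc2c(O)cc(O)cc2O)cc(Oc2c(O)cc(O)c(-c3c(O)cc(O)cc3O)c2O)c1 | target

Total step count: 8 steps.
Longest linear sequence: 6 steps (steps 3, 4, 5, 6, 7, 8, from 3,5-dimethoxyphenol 6).

Steps most likely to fail

Step 7. The oxidant may attack the untethered ring A or the more electron-rich product as readily as ring C, leading to intermolecular coupling or quinone formation, and the Lewis acid may ionise the acetal. The fallback makes the biaryl bond by cross-coupling; it sets out from 1, uses 3, and comes back to the route at 12. O-Benzylation of 1 (BnBr, K2CO3, DMF) should give 2-(benzyloxy)-1,3,5-trimethoxybenzene F1. NBS in MeCN at 0 °C should brominate one of its two equivalent free positions to give 2-(benzyloxy)-4-bromo-1,3,5-trimethoxybenzene F2. Suzuki–Miyaura coupling of F2 with commercial (2,4,6-trimethoxyphenyl)boronic acid (Pd(OAc)2, SPhos, K3PO4, toluene/H2O, 100 °C) should give 3-(benzyloxy)-2,2',4,4',6,6'-hexamethoxy-1,1'-biphenyl F3. Hydrogenolysis (H2, Pd/C, EtOAc) frees 2,2',4,4',6,6'-hexamethoxy-[1,1'-biphenyl]-3-ol F4. Ullmann coupling of F4 with 3 under the conditions of step 6 gives 2,2',4,4',6,6'-hexamethoxy-3-[3-methoxy-5-(2,4,6-trimethoxyphenoxy)phenoxy]-1,1'-biphenyl F5, and BBr3 as in step 8 converts F5 into 12.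

Step 4. Chlorination or sulfenylation of the trioxygenated ring may compete with chlorination at sulfur, and the α-chloro ether may alkylate itself on concentration. The fallback brings in the acetal carbon as a dihalomethane after the triaryl backbone is complete; it sets out from 5, uses 3 and 6, and comes back at 10. Monobenzylation of 5 (BnBr 1.0 equiv, K2CO3, acetone, argon), with the same site preference as step 5, should give 4-(benzyloxy)-2,6-dimethoxyphenol F6. Ullmann coupling of F6 with 3 as in step 6 gives 5-(benzyloxy)-1,3-dimethoxy-2-[3-methoxy-5-(2,4,6-trimethoxyphenoxy)phenoxy]benzene F7. Hydrogenolysis (H2, Pd/C, EtOAc) gives 3,5-dimethoxy-4-[3-methoxy-5-(2,4,6-trimethoxyphenoxy)phenoxy]phenol F8. Heating F8 with an excess of 6 (5 equiv) and CH2Br2 (Cs2CO3, DMF, 60 °C) should give the mixed formal 10 together with bis(3,5-dimethoxyphenoxy)methane F9, which is removed by chromatography.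

Step 8. The bromomethyl ether released when the acetal opens may alkylate the electron-rich rings before all methyl ethers are cleaved, and demethylation may stop short. The fallback removes the bridge first with a soft nucleophile that captures its carbon; it sets out from 11 and comes back at 12. AlCl3 with EtSH in CH2Cl2 at 0 °C should excise the methylene group as bis(ethylsulfanyl)methane and give 4,4',6,6'-tetramethoxy-5-[3-methoxy-5-(2,4,6-trimethoxyphenoxy)phenoxy]-[1,1'-biphenyl]-2,2'-diol F10. Any partial demethylation at this stage is harmless, since BBr3 as in step 8 then converts F10 into 12.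

Further compounds
F1 | step 7 | 2-(benzyloxy)-1,3,5-trimethoxybenzene | COc1cc(OC)c(OCc2ccccc2)c(OC)c1
F2 | step 7 | 2-(benzyloxy)-4-bromo-1,3,5-trimethoxybenzene | COc1cc(OC)c(Br)c(OC)c1OCc1ccccc1
F3 | step 7 | 3-(benzyloxy)-2,2',4,4',6,6'-hexamethoxy-1,1'-biphenyl | COc1cc(OC)c(-c2c(OC)cc(OC)cc2OC)c(OC)c1OCc1ccccc1
F4 | step 7 | 2,2',4,4',6,6'-hexamethoxy-[1,1'-biphenyl]-3-ol | COc1cc(OC)c(-c2c(OC)cc(OC)cc2OC)c(OC)c1O
F5 | step 7 | 2,2',4,4',6,6'-hexamethoxy-3-[3-methoxy-5-(2,4,6-trimethoxyphenoxy)phenoxy]-1,1'-biphenyl | COc1cc(Oc2c(OC)cc(OC)cc2OC)cc(Oc2c(OC)cc(OC)c(-c3c(OC)cc(OC)cc3OC)c2OC)c1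
F6 | step 4 | 4-(benzyloxy)-2,6-dimethoxyphenol | COc1cc(OCc2ccccc2)cc(OC)c1O
F7 | step 4 | 5-(benzyloxy)-1,3-dimethoxy-2-[3-methoxy-5-(2,4,6-trimethoxyphenoxy)phenoxy]benzene | COc1cc(Oc2c(OC)cc(OC)cc2OC)cc(Oc2c(OC)cc(OCc3ccccc3)cc2OC)c1
F8 | step 4 | 3,5-dimethoxy-4-[3-methoxy-5-(2,4,6-trimethoxyphenoxy)phenoxy]phenol | COc1cc(Oc2c(OC)cc(OC)cc2OC)cc(Oc2c(OC)cc(O)cc2OC)c1
F9 | step 4 | bis(3,5-dimethoxyphenoxy)methane (co-product, discarded) | COc1cc(OCOc2cc(OC)cc(OC)c2)cc(OC)c1
F10 | step 8 | 4,4',6,6'-tetramethoxy-5-[3-methoxy-5-(2,4,6-trimethoxyphenoxy)phenoxy]-[1,1'-biphenyl]-2,2'-diol | COc1cc(Oc2c(OC)cc(OC)cc2OC)cc(Oc2c(OC)cc(O)c(-c3c(O)cc(OC)cc3OC)c2OC)c1
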